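Everything rests on opening ring C at O1–C8a and C4–C4a. Ring A then becomes an aryne, and the rest becomes an acyclic (S)-β-hydroxy ester that already carries C2 and the (R)-oxirane. In the key step fluoride unmasks 3,5-bis(allyloxy)-6-prenylbenzyne from its o-silylaryl triflate. The C2 oxygen of the hydroxy ester adds to C8a, and the resulting C4a carbanion acylates on the ester, closing ring C in one operation. The step exploits the C5 oxygen of ring A next to C4a, which polarises the C4a–C8a aryne bond so that oxygen attacks C8a. The two prenyl units stay distinct because they arrive on separate fragments. Neutral Pd(0) deallylation ends the route.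

Key step: step 10

Remark: the SMILES is read as (2S) at C2 of ring C and (R) at the oxirane CH. Flavanone numbering (O1, C2–C4, C4a, C5–C8, C8a) is used throughout, and "prenyl" means 3-methylbut-2-enyl.

Step 1
Reactants: 1 4'-hydroxyacetophenone; 2 prenyl bromide
Product: 3 1-[4-hydroxy-3-prenylphenyl]ethanone
Conditions: KOH (1.1 equiv), H2O, rt; then dilute acid
Reagents that add atoms: none
Why: Known ortho C-prenylation of an ambident phenoxide, in which water hydrogen-bonds the oxygen so the allylic bromide is taken up at the ring carbon ortho to O (para is blocked by acetyl).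

Step 2
Reactants: 3 1-[4-hydroxy-3-prenylphenyl]ethanone
Product: 4 1-[4-(allyloxy)-3-prenylphenyl]ethanone
Conditions: allyl bromide, K2CO3, acetone, reflux
Reagents that add atoms: allyl bromide C=CCBr
Why: Williamson ether synthesis, with allyl chosen because it survives base, hydride transfer, dioxirane and fluoride and leaves at the end under neutral Pd(0) catalysis.

Step 3
Reactants: 4 1-[4-(allyloxy)-3-prenylphenyl]ethanone
Product: 5 methyl 3-[4-(allyloxy)-3-prenylphenyl]-3-oxopropanoate
Conditions: NaH (2.5 equiv), (MeO)2CO, THF, reflux; then dilute HCl, 0 °C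
Reagents that add atoms: dimethyl carbonate COC(=O)OC
Why: Crossed Claisen condensation of the ketone enolate with dimethyl carbonate, driven by deprotonation of the β-keto ester, with the aryl allyl ether and the prenyl group inert to NaH.

Step 4
Reactants: 5 methyl 3-[4-(allyloxy)-3-prenylphenyl]-3-oxopropanoate
Product: 6 methyl (3S)-3-[4-(allyloxy)-3-prenylphenyl]-3-hydroxypropanoate
Conditions: RuCl[(S,S)-TsDPEN](p-cymene) (1 mol %), HCO2H–Et3N (5:2), 35 °C
Reagents that add atoms: none
Why: Noyori–Ikariya asymmetric transfer hydrogenation, in which the (S,S)-TsDPEN–Ru hydride delivers H to the Re face of the aryl ketone through the outer-sphere six-membered transition state (CH/π contact to the aryl ring), setting the future C2 as (S) and leaving both C=C bonds untouched.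

Step 5
Reactants: 6 methyl (3S)-3-[4-(allyloxy)-3-prenylphenyl]-3-hydroxypropanoate
Product: 7 methyl (3S)-3-[4-(allyloxy)-3-{[(2R)-3,3-dimethyloxiran-2-yl]methyl}phenyl]-3-hydroxypropanoate
Conditions: D-fructose-derived Shi ketone (30 mol %), Oxone, K2CO3, Bu4NHSO4 (cat.), MeCN–DMM/aq Na2B4O7–Na2EDTA buffer (pH ≈ 10.5), 0 °C
Reagents that add atoms: Oxone (potassium peroxymonosulfate) [K+].[O-]S(=O)(=O)OO
Why: Shi asymmetric epoxidation, in which the dioxirane of the D-fructose-derived ketone attacks the electron-rich trisubstituted prenyl C=C through the spiro transition state and sets the (R)-oxirane carbon under catalyst control, while the monosubstituted allyl C=C reacts much more slowly.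

Step 6
Reactants: 8 phloroglucinol
Product: 9 3,5-bis(allyloxy)phenol
Conditions: allyl bromide (2.0 equiv), K2CO3, DMF, rt
Reagents that add atoms: allyl bromide C=CCBr
Why: Twofold Williamson etherification run with two equivalents of halide, the statistical mixture of mono-, di- and triethers being separable by chromatography because the polarities differ strongly.

Step 7
Reactants: 9 3,5-bis(allyloxy)phenol
Product: 10 2-bromo-3,5-bis(allyloxy)phenol
Conditions: NBS (1.0 equiv), CH2Cl2, −78 → −40 °C, dark
Reagents that add atoms: N-bromosuccinimide O=C1CCC(=O)N1Br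
Why: Electrophilic aromatic bromination of a very electron-rich ring at low temperature, far faster than attack on the allyl C=C bonds and directed ortho to the free OH because the site between the two allyloxy groups is more hindered.

Step 8
Reactants: 10 2-bromo-3,5-bis(allyloxy)phenol; 2 prenyl bromide
Product: 11 2-bromo-3,5-bis(allyloxy)-6-prenylphenol
Conditions: NaH (1.05 equiv), toluene, 0 °C; then 2, rt
Reagents that add atoms: none
Why: Ortho-selective C-alkylation of a sodium phenoxide held as a tight ion pair in a non-polar solvent, in which the only free ortho carbon (future C8) attacks the primary terminus of the allylic bromide.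

Step 9
Reactants: 11 2-bromo-3,5-bis(allyloxy)-6-prenylphenol
Product: 14 3,5-bis(allyloxy)-6-prenyl-2-(trimethylsilyl)phenyl triflate, via aryl trimethylsilyl ether 12 (not isolated), via lithium silylphenoxide 13 (not isolated)
Conditions: HMDS, THF, 65 °C, then evaporate; n-BuLi (1.1 equiv), THF, −78 °C; Tf2O (1.2 equiv), −78 → 0 °C
Reagents that add atoms: hexamethyldisilazane C[Si](C)(C)N[Si](C)(C)C; triflic anhydride O=S(=O)(C(F)(F)F)OS(=O)(=O)C(F)(F)F
Why: O-silylation, Br/Li exchange, retro-Brook 1,3-O→C silyl shift and O-triflation in one flask, the standard entry to o-silylaryl triflates, with exchange at −78 °C outrunning metalation of the allyl or prenyl CH2 groups.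

Step 10
Reactants: 7 methyl (3S)-3-[4-(allyloxy)-3-{[(2R)-3,3-dimethyloxiran-2-yl]methyl}phenyl]-3-hydroxypropanoate; 14 3,5-bis(allyloxy)-6-prenyl-2-(trimethylsilyl)phenyl triflate
Product: 17 (2S)-5,7-bis(allyloxy)-2-[4-(allyloxy)-3-{[(2R)-3,3-dimethyloxiran-2-yl]methyl}phenyl]-8-prenylchroman-4-one, via aryne 15 (not isolated), via aryl anion 16 (not isolated)
Conditions: KF (3 equiv), 18-crown-6 (3 equiv), 4 Å MS, THF, −20 → 0 °C, slow addition of 14 (1.5 equiv)
Reagents that add atoms: none
Why: Proposed new method: fluoride attacks the SiMe3 group of 14 and triflate leaves to give aryne 15, the fluoride-activated C2–OH of 7 adds through oxygen to C8a, and the C4a carbanion 16 so formed attacks the methyl ester and expels methoxide, so that O1–C8a and C4–C4a are made in one operation. The closest known reaction types are the tandem O-arylation/acyl capture of salicylate esters by arynes (xanthone annulation), aryne insertion into the N–C(O) bond of β-lactams (2,3-dihydroquinolin-4-ones) and the fluoride-mediated O–H insertion of arynes into aliphatic alcohols; what is new is an aliphatic secondary β-hydroxy ester as the O/C(=O) partner. Ring C closes in the 6-exo-trig mode (aryl carbanion onto the ester carbonyl through a six-membered tetrahedral intermediate). No stereocenter is created: C2 keeps its (S) configuration because its C–O bond is never broken, and the (R)-oxirane is a spectator. The step needs regioselectivity, which the C5 allyloxy group secures (its inductive pull distorts the aryne so that nucleophiles attack the distal C8a and charge builds at C4a next to C5–O, the C8 prenyl CH2 being only a small steric counterweight), and it needs acyl capture to outrun protonation, which the intramolecular six-ring trajectory, aprotic THF, excess fluoride (HF bound as bifluoride) and sieves (methanol uptake) favour. The low temperature and the scavenging of methoxide by surplus 14 or 15 should hold back E1cB opening of ring C and attack of THF on the aryne, and so protect C2.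

Step 11
Reactants: 17 (2S)-5,7-bis(allyloxy)-2-[4-(allyloxy)-3-{[(2R)-3,3-dimethyloxiran-2-yl]methyl}phenyl]-8-prenylchroman-4-one
Product: 18 (2S)-5,7-dihydroxy-2-[4-hydroxy-3-{[(2R)-3,3-dimethyloxiran-2-yl]methyl}phenyl]-8-prenylchroman-4-one (CNP0324151.1)
Conditions: Pd(PPh3)4 (10 mol %), PhNHMe (9 equiv), degassed THF, rt, dark; pH 7 buffer work-up
Reagents that add atoms: none
Why: Tsuji–Trost-type deallylation, in which Pd(0) ionises the three aryl allyl ethers and the weakly basic amine traps the π-allyl units, giving a near-neutral medium in which the isolated oxirane, the prenyl C=C and the base-labile C2 centre should persist.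

Compound list
1 | 4'-hydroxyacetophenone | CC(=O)c1ccc(O)cc1 | starting material
2 | prenyl bromide (1-bromo-3-methylbut-2-ene) | CC(C)=CCBr | starting material
3 | 1-[4-hydroxy-3-prenylphenyl]ethanone | CC(=O)c1ccc(O)c(CC=C(C)C)c1 | intermediate
4 | 1-[4-(allyloxy)-3-prenylphenyl]ethanone | CC(=O)c1ccc(OCC=C)c(CC=C(C)C)c1 | intermediate
5 | methyl 3-[4-(allyloxy)-3-prenylphenyl]-3-oxopropanoate | COC(=O)CC(=O)c1ccc(OCC=C)c(CC=C(C)C)c1 | intermediate
6 | methyl (3S)-3-[4-(allyloxy)-3-prenylphenyl]-3-hydroxypropanoate | COC(=O)C[C@H](O)c1ccc(OCC=C)c(CC=C(C)C)c1 | intermediate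
7 | methyl (3S)-3-[4-(allyloxy)-3-{[(2R)-3,3-dimethyloxiran-2-yl]methyl}phenyl]-3-hydroxypropanoate | COC(=O)C[C@H](O)c1ccc(OCC=C)c(C[C@H]2OC2(C)C)c1 | intermediate
8 | phloroglucinol | Oc1cc(O)cc(O)c1 | starting material
9 | 3,5-bis(allyloxy)phenol | Oc1cc(OCC=C)cc(OCC=C)c1 | intermediate
10 | 2-bromo-3,5-bis(allyloxy)phenol | Oc1cc(OCC=C)cc(OCC=C)c1Br | intermediate
11 | 2-bromo-3,5-bis(allyloxy)-6-prenylphenol | Oc1c(Br)c(OCC=C)cc(OCC=C)c1CC=C(C)C | intermediate
12 | [2-bromo-3,5-bis(allyloxy)-6-prenylphenoxy]trimethylsilane (not isolated) | C[Si](C)(C)Oc1c(Br)c(OCC=C)cc(OCC=C)c1CC=C(C)C | intermediate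
13 | lithium 3,5-bis(allyloxy)-6-prenyl-2-(trimethylsilyl)phenoxide (not isolated) | [Li+].[O-]c1c([Si](C)(C)C)c(OCC=C)cc(OCC=C)c1CC=C(C)C | intermediate
14 | 3,5-bis(allyloxy)-6-prenyl-2-(trimethylsilyl)phenyl triflate | CC(C)=CCc1c(OCC=C)cc(OCC=C)c([Si](C)(C)C)c1OS(=O)(=O)C(F)(F)F | intermediate
15 | 3,5-bis(allyloxy)-6-prenylbenzyne (not isolated) | CC(C)=CCC1=C(OCC=C)C=C(OCC=C)C#C1 | intermediate
16 | potassium salt of the C4a aryl anion of the O-arylated hydroxy ester (not isolated) | [K+].COC(=O)C[C@H](Oc1[c-]c(OCC=C)cc(OCC=C)c1CC=C(C)C)c1ccc(OCC=C)c(C[C@H]2OC2(C)C)c1 | intermediate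
17 | (2S)-5,7-bis(allyloxy)-2-[4-(allyloxy)-3-{[(2R)-3,3-dimethyloxiran-2-yl]methyl}phenyl]-8-prenylchroman-4-one | CC(C)=CCc1c(OCC=C)cc(OCC=C)c2c1O[C@H](c1ccc(OCC=C)c(C[C@H]3OC3(C)C)c1)CC2=O | intermediate
18 | (2S)-5,7-dihydroxy-2-[4-hydroxy-3-{[(2R)-3,3-dimethyloxiran-2-yl]methyl}phenyl]-8-prenylchroman-4-one | CC(C)=CCc1c(O)cc(O)c2c1O[C@H](c1ccc(O)c(C[C@H]3OC3(C)C)c1)CC2=O | target

Total step count: 11. Longest linear sequence: 7 steps (steps 1–5, 10, 11). The ring A branch (steps 6–9) joins at step 10.

Steps most likely to fail

**Step 10.**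
- The aryl anion may be protonated faster than it acylates, so the sequence stalls after the C–O bond.
- The hindered secondary alcohol may add too slowly next to the prenyl group, so that ene or [2+2] reactions of the aryne with the trisubstituted alkenes take over.
- Base-induced E1cB opening and reclosure of ring C may erode the C2 configuration.

The fallback uses known chemistry and closes ring C at O1–C2. It sets out from 5 and 11 and comes back at 17. Transfer hydrogenation of 5 with the (R,R)-TsDPEN–Ru catalyst gives methyl (3R)-3-[4-(allyloxy)-3-prenylphenyl]-3-hydroxypropanoate F1. Shi epoxidation as in step 5 gives methyl (3R)-3-[4-(allyloxy)-3-{[(2R)-3,3-dimethyloxiran-2-yl]methyl}phenyl]-3-hydroxypropanoate F2. MeNHOMe·HCl/i-PrMgCl (THF, −20 °C) converts it into the corresponding (3R)-N-methoxy-N-methyl-3-hydroxypropanamide F3. Double lithiation of 11 (n-BuLi, 2.1 equiv, THF, −78 °C) and addition to the magnesium alkoxide of F3 gives (3R)-1-[2-hydroxy-4,6-bis(allyloxy)-3-prenylphenyl]-3-[4-(allyloxy)-3-{[(2R)-3,3-dimethyloxiran-2-yl]methyl}phenyl]-3-hydroxypropan-1-one F4. An intramolecular Mitsunobu etherification (PPh3, DIAD, THF, 0 °C) then closes ring C with inversion at the carbinol carbon, (R) to (2S), and delivers 17.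

**Step 11.**
- Once the 4'-phenol is free, traces of acid or base may trigger its attack on the neighbouring oxirane.
- The π-allyl-Pd species may C-allylate the electron-rich ring A.
- Phenoxide formation may open ring C and racemise C2.

The fallback replaces direct liberation by a protecting-group exchange. It sets out from 17 and comes back at 18. Reductive allyl transfer with Pd(PPh3)4/PhSiH3 (CH2Cl2, rt) hands each oxygen over to silicon and gives the tris(O-phenylsilyl) ether of the target F5, so that no free phenol sits beside palladium. Brief solvolysis in MeOH/pH 7 buffer at 0 °C then releases 18.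

**Step 8.**
- O-alkylation may win over C-alkylation.
- Attack may occur at the carbon between the two allyloxy groups.
- A second alkylation may follow.

The fallback sets out from 10 and comes back at 11. Deliberate O-prenylation (2, K2CO3, acetone) gives 2-bromo-3,5-bis(allyloxy)-1-(prenyloxy)benzene F6. A clay-promoted formal [1,3]-shift of the ionisable prenyl group (montmorillonite K10, CH2Cl2, 0 °C to rt) moves it to the free ortho carbon, while the non-ionisable allyl ethers stay in place.

Further compounds
F1 | step 10 | methyl (3R)-3-[4-(allyloxy)-3-prenylphenyl]-3-hydroxypropanoate | COC(=O)C[C@@H](O)c1ccc(OCC=C)c(CC=C(C)C)c1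
F2 | step 10 | methyl (3R)-3-[4-(allyloxy)-3-{[(2R)-3,3-dimethyloxiran-2-yl]methyl}phenyl]-3-hydroxypropanoate | COC(=O)C[C@@H](O)c1ccc(OCC=C)c(C[C@H]2OC2(C)C)c1
F3 | step 10 | (3R)-3-[4-(allyloxy)-3-{[(2R)-3,3-dimethyloxiran-2-yl]methyl}phenyl]-3-hydroxy-N-methoxy-N-methylpropanamide | CON(C)C(=O)C[C@@H](O)c1ccc(OCC=C)c(C[C@H]2OC2(C)C)c1
F4 | step 10 | (3R)-1-[2-hydroxy-4,6-bis(allyloxy)-3-prenylphenyl]-3-[4-(allyloxy)-3-{[(2R)-3,3-dimethyloxiran-2-yl]methyl}phenyl]-3-hydroxypropan-1-one | CC(C)=CCc1c(OCC=C)cc(OCC=C)c(C(=O)C[C@@H](O)c2ccc(OCC=C)c(C[C@H]3OC3(C)C)c2)c1O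
F5 | step 11 | tris(O-phenylsilyl) ether of the target | CC(C)=CCc1c(O[SiH2]c2ccccc2)cc(O[SiH2]c2ccccc2)c2c1O[C@H](c1ccc(O[SiH2]c3ccccc3)c(C[C@H]3OC3(C)C)c1)CC2=O
F6 | step 8 | 2-bromo-3,5-bis(allyloxy)-1-(prenyloxy)benzene | CC(C)=CCOc1cc(OCC=C)cc(OCC=C)c1Br
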